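The summer run is the hottest earlier run and a relative of the north flask: it has the same activator and capture agent charges, at 34 °C against 40 °C, but twice the substrate.

| flask | substrate | activator | capture agent | temperature | remark | time |
|---|---|---|---|---|---|---|
| winter | 0.050 M | 0.12 M | 2 mM | 18 °C | run made earlier |  |
| summer | 0.20 M | 0.12 M | 2 mM | 34 °C | run made earlier |  |
| autumn | 0.10 M | 0.18 M | 2 mM | 18 °C | run made earlier |  |
| north | 0.10 M | 0.120 M | 2.00 mM | 40 °C |  | 20 h |
| east | 0.10 M | 0.120 M | 2.00 mM | 25 °C |  | 20 h |
| north-west | 0.10 M | 0.120 M | 2.00 mM | 10 °C |  | 20 h |

| run | time / h | ring / % |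
|---|---|---|
| winter | 2.50 | 0 |
| winter | 8.00 | 7.2 |
| winter | 15.0 | 23.5 |
| winter | 20.0 | 30.2 |
| winter | 30.0 | 44.5 |
| winter | 40.0 | 55.4 |
| summer | 0.833 | 2.1 |
| summer | 2.50 | 14.6 |
| summer | 5.00 | 27.5 |
| summer | 6.00 | 26.7 |
| summer | 10.0 | 30.6 |
| summer | 12.0 | 27.5 |
| summer | 15.0 | 26.1 |
| autumn | 4.00 | 3.4 |
| autumn | 8.00 | 12.2 |
| autumn | 15.0 | 28.0 |
| autumn | 25.0 | 46.7 |
| autumn | 40.0 | 57.9 |

(standard deviation of a reading: 1 percentage point)

- the analysis behind the earlier runs scatters by 1 percentage point, standard deviation

* the flask with the highest amount of ring, in percent of the substrate charged ("all alike" if they lie within 1.5 percentage points) (north / east / north-west / all alike)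
* final ring, as a percentage of the substrate charged, in north
* final ring, as a percentage of the substrate charged, in east
* final ring, as a percentage of the substrate charged, in north-west

The winter run, at 18 °C, is still climbing at its last reading, 55.4% after 40.0 h, and the autumn run likewise reaches 57.9%. The summer run instead tops out at a reading of 30.6% after 10.0 h and stands at 26.1% after 15.0 h, a fall of 4.5 percentage points against a scatter of 1 point. A falling reading means that ring leaves faster than it arrives. These two summer readings give 0.0318 /h: this is the net fade, the natural logarithm of c(ring) at the top over c(ring) later, divided by the hours between. If ring is lost by a first-order step, the net fade lies below the loss constant of ring while ring still arrives, so this figure is an estimate of a floor; it carries the scatter, and the top reading stands above its neighbours at 6.00 h and 12.0 h.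

The reckoning made here treats that loss as a correction to a peak. It assumes, roughly, that north tops out like the summer reading, at the same height and time, and lets ring fade over the remaining 10.0 h, which gives an estimate of 22.3%. North is hotter than the summer run and should fade faster, so this estimate is on the high side.

The forecast gives 25% for north, 40% for east and 12% for north-west, with east highest. It reads the stall as a ceiling: “This suggests an exothermic equilibrium, or activator dying when hot”. Its north value stands above the reckoning here; the two part on whether ring in north holds level or keeps falling.

The flasks give 15.7% in north, 43.1% in east and 8.44% in north-west, so east is highest, as forecast.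

    ring → over-reaction product (k = 5.10 × 10⁻⁶ /s, Ea = 101 kJ/mol)
    substrate + activated form → open dimer (k = 6.60 × 10⁻⁵ /M/s, Ea = 80.0 kJ/mol)
    activated form → ring (k = 9.00 × 10⁻⁵ /s, Ea = 104 kJ/mol)
    substrate + activator → activated form (k = 1.60 × 10⁻⁴ /M/s, Ea = 59.0 kJ/mol)
    capture agent + activated form → trapped intermediate (k = 6.10 × 10⁻⁴ /M/s, Ea = 70.0 kJ/mol)
    (constants at 25 °C)

The north flask falls from 31.4% ring at 10.0 h to 15.7% at 20.0 h, a net fade of 0.0691 /h, steeper than the value read from the summer run. Ring in north is a kinetic product on its way to over-reaction product, not an equilibrium one. The step from ring to over-reaction product is the main reason for the low end value in north: without that step the north flask ends at 82.3% ring instead of 15.7%. The east flask stands at 43.1% after 20 h and at 5.48% after 200 h, a mean net fade of 0.0115 /h over that span, under the loss constant of 0.0184 /h at 25 °C.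

The data come from a simulation on assumed constants, noise included.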